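## Retrosynthetic overview

1. The C1–O ester is put on the citronellol piece at the start, and the last step only unmasks the phenol and the two diols. No ring is formed: the target is acyclic, and both dioxolane rings are bought (L-tartrate acetonide) and opened at the end.
2. C13–C14: 9-BBN hydroboration of a C12=C13 vinyl carbinol and B-alkyl Suzuki coupling with the C14–C24 iodide.
3. C5–C6: photochemical iron/nickel decarboxylative alkyl–alkyl coupling (new) of the citronellol-derived acid (C1–C5, brings C3) with the C6–C13 iodide.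
4. Both oxygenated blocks (C6–C11 and C14–C19) come from one common intermediate, made by photochemical nickel decarboxylative coupling of the tartrate half-ester with (R)-BrCH2CH(CH3)CH2Cl (C8–C9 and C16–C17 bonds; C9/C17 set trans, C7/C15 bought).
5. From that intermediate: C11 by chelation-controlled vinyl addition to the methyl ketone; C18 by a second photochemical decarboxylative (isopropenyl) coupling, C19 by anti hydroboration, and the tail by alkyl–alkyl Suzuki coupling.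

Assumption: chain carbons are numbered C1–C24 from the ester oxygen, and (R)-1-bromo-3-chloro-2-methylpropane (the Roche-ester-derived dihalide) is taken as a purchasable building block.

## Route

Step 1
Reactants: 1 dimethyl (4R,5R)-2,2-dimethyl-1,3-dioxolane-4,5-dicarboxylate (dimethyl 2,3-O-isopropylidene-L-tartrate)
Product: 2 (4R,5R)-5-(methoxycarbonyl)-2,2-dimethyl-1,3-dioxolane-4-carboxylic acid
Conditions: KOH (1.0 equiv), MeOH, 0 °C to rt; then 1 M HCl to pH 3
Reagents that add atoms: potassium hydroxide [K+].[OH-]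
Why: Mono-saponification of a C2-symmetric diester stops at the half-ester because the carboxylate deactivates the second ester; no stereocentre is touched.

Step 2
Reactants: 2 (4R,5R)-5-(methoxycarbonyl)-2,2-dimethyl-1,3-dioxolane-4-carboxylic acid; 3 (R)-1-bromo-3-chloro-2-methylpropane
Product: 4 methyl (4R,5S)-5-[(2S)-3-chloro-2-methylpropyl]-2,2-dimethyl-1,3-dioxolane-4-carboxylate
Conditions: Ir[dF(CF3)ppy]2(dtbbpy)PF6 (2 mol%), NiCl2·glyme (10 mol%), 4,4′-dimethoxy-2,2′-bipyridine (10 mol%), K2CO3, H2O (20 equiv), MeCN, 450 nm LEDs, rt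
Reagents that add atoms: none
Why: Nickel/photoredox decarboxylative sp3–sp3 cross-coupling: the dioxolanyl radical left after CO2 loss is joined through nickel to the C–Br end of 3 (C–Cl inert) on the ring face away from the neighbouring CO2Me, so the new centre (C9 or C17) is set trans by the surviving tartrate centre, and C7/C15 is bought in 3.

Step 3
Reactants: 4 methyl (4R,5S)-5-[(2S)-3-chloro-2-methylpropyl]-2,2-dimethyl-1,3-dioxolane-4-carboxylate
Product: 5 (4R,5S)-5-[(2S)-3-chloro-2-methylpropyl]-2,2-dimethyl-1,3-dioxolane-4-carboxylic acid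
Conditions: LiOH·H2O, THF–H2O, 0 °C; then 1 M HCl to pH 3
Reagents that add atoms: lithium hydroxide [Li+].[OH-]
Why: Plain ester saponification; the primary chloride and the acetonide survive cold hydroxide, and the trans ring is the thermodynamic one.

Step 4
Reactants: 5 (4R,5S)-5-[(2S)-3-chloro-2-methylpropyl]-2,2-dimethyl-1,3-dioxolane-4-carboxylic acid
Product: 6 (4S,5S)-4-[(2S)-3-chloro-2-methylpropyl]-2,2-dimethyl-5-(prop-1-en-2-yl)-1,3-dioxolane
Conditions: CH2=C(CH3)Br (3 equiv), Ir[dF(CF3)ppy]2(dtbbpy)PF6 (1 mol%), NiCl2·glyme (10 mol%), 4,4′-di-tert-butyl-2,2′-bipyridine (10 mol%), Cs2CO3, DMSO, 450 nm LEDs, rt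
Reagents that add atoms: 2-bromopropene CC(Br)=C
Why: Nickel/photoredox decarboxylative alkenylation of an α-oxy acid with a vinyl bromide; the C18 radical is re-bonded trans to the C17 side chain, so C18 is reset by C17.

Step 5
Reactants: 6 (4S,5S)-4-[(2S)-3-chloro-2-methylpropyl]-2,2-dimethyl-5-(prop-1-en-2-yl)-1,3-dioxolane
Product: 8 (4S,5S)-4-[(2S)-3-chloro-2-methylpropyl]-5-[(2S)-heptan-2-yl]-2,2-dimethyl-1,3-dioxolane, via B-alkyl-9-BBN adduct 7 (not isolated)
Conditions: 9-BBN (1.3 equiv), THF, 0 °C to rt; then n-BuBr (2 equiv), Pd(OAc)2 (4 mol%), PCy3 (8 mol%), K3PO4·H2O, THF, rt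
Reagents that add atoms: 9-borabicyclo[3.3.1]nonane B1C2CCCC1CCC2 (atoms kept in 7 only); 1-bromobutane CCCCBr
Why: Uncatalysed 9-BBN hydroboration of a 1,1-disubstituted alkene next to an oxygenated stereocentre is anti-selective (allylic H eclipses the alkene, B–H adds opposite the ring carbon; A(1,3)-strain model), fixing C19 from C18, and the primary alkylborane then undergoes Pd/PCy3 alkyl–alkyl Suzuki–Miyaura coupling at rt, where the alkyl chloride is inert.

Step 6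
Reactants: 8 (4S,5S)-4-[(2S)-3-chloro-2-methylpropyl]-5-[(2S)-heptan-2-yl]-2,2-dimethyl-1,3-dioxolane
Product: 9 (4S,5S)-4-[(2S)-heptan-2-yl]-5-[(2S)-3-iodo-2-methylpropyl]-2,2-dimethyl-1,3-dioxolane
Conditions: NaI (5 equiv), 2-butanone, reflux
Reagents that add atoms: sodium iodide [Na+].[I-]
Why: Finkelstein halide exchange (SN2 at a primary CH2, driven by NaCl precipitation); no stereocentre is involved.

Step 7
Reactants: 4 methyl (4R,5S)-5-[(2S)-3-chloro-2-methylpropyl]-2,2-dimethyl-1,3-dioxolane-4-carboxylate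
Product: 11 1-{(4R,5S)-5-[(2S)-3-chloro-2-methylpropyl]-2,2-dimethyl-1,3-dioxolan-4-yl}ethan-1-one, via Weinreb amide 10 (not isolated)
Conditions: MeNH(OMe)·HCl, i-PrMgCl, THF, −20 °C; then CH3MgBr, −20 to 0 °C; aq. NH4Cl
Reagents that add atoms: N,O-dimethylhydroxylamine hydrochloride CNOC.Cl (atoms kept in 10 only); methylmagnesium bromide C[Mg]Br
Why: One-pot Weinreb ketone synthesis; the chelated tetrahedral adduct stops over-addition, and the trans ring centre next to the carbonyl is the stable one.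

Step 8
Reactants: 11 1-{(4R,5S)-5-[(2S)-3-chloro-2-methylpropyl]-2,2-dimethyl-1,3-dioxolan-4-yl}ethan-1-one
Product: 12 (2R)-2-{(4R,5S)-5-[(2S)-3-chloro-2-methylpropyl]-2,2-dimethyl-1,3-dioxolan-4-yl}but-3-en-2-ol
Conditions: MgBr2·OEt2 (1.5 equiv), CH2Cl2, −78 °C; CH2=CHMgBr (THF solution), −78 °C; aq. NH4Cl
Reagents that add atoms: vinylmagnesium bromide C=C[Mg]Br
Why: Cram-chelate-controlled Grignard addition: magnesium bridges the ketone oxygen and the α ring oxygen and vinyl attacks the face opposite C9, giving the (R)-tertiary alcohol at C11 with O10 and O11 syn.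

Step 9
Reactants: 12 (2R)-2-{(4R,5S)-5-[(2S)-3-chloro-2-methylpropyl]-2,2-dimethyl-1,3-dioxolan-4-yl}but-3-en-2-ol
Product: 13 (2R)-2-{(4R,5S)-5-[(2S)-3-iodo-2-methylpropyl]-2,2-dimethyl-1,3-dioxolan-4-yl}but-3-en-2-ol
Conditions: NaI (5 equiv), NaHCO3, 2-butanone, reflux
Reagents that add atoms: sodium iodide [Na+].[I-]
Why: Finkelstein exchange under neutral buffered conditions, which the tertiary allylic alcohol and acetonide tolerate.

Step 10
Reactants: 14 (S)-citronellol [(3S)-3,7-dimethyloct-6-en-1-ol]; 15 3-[4-(benzyloxy)phenyl]propanoic acid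
Product: 16 (3S)-3,7-dimethyloct-6-en-1-yl 3-[4-(benzyloxy)phenyl]propanoate
Conditions: EDC·HCl, DMAP (cat.), CH2Cl2, rt
Reagents that add atoms: none
Why: Carbodiimide (Steglich-type) esterification of a primary alcohol; C3 is bought in 14.

Step 11
Reactants: 16 (3S)-3,7-dimethyloct-6-en-1-yl 3-[4-(benzyloxy)phenyl]propanoate
Product: 18 (4S)-6-({3-[4-(benzyloxy)phenyl]propanoyl}oxy)-4-methylhexanoic acid, via aldehyde 17 (not isolated)
Conditions: O3, CH2Cl2–MeOH, −78 °C (Sudan red end point); Me2S, −78 °C to rt; then NaClO2, NaH2PO4, 2-methylbut-2-ene, t-BuOH–H2O, rt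
Reagents that add atoms: ozone [O-][O+]=O; sodium chlorite [Na+].[O-]Cl=O
Why: Ozonolysis of the trisubstituted alkene (far faster than attack on the aryl benzyl ether) followed by Pinnick oxidation of the crude aldehyde; C3 is untouched.

Step 12
Reactants: 13 (2R)-2-{(4R,5S)-5-[(2S)-3-iodo-2-methylpropyl]-2,2-dimethyl-1,3-dioxolan-4-yl}but-3-en-2-ol; 18 (4S)-6-({3-[4-(benzyloxy)phenyl]propanoyl}oxy)-4-methylhexanoic acid
Product: 19 (3S,7R)-8-{(4S,5R)-5-[(2R)-2-hydroxybut-3-en-2-yl]-2,2-dimethyl-1,3-dioxolan-4-yl}-3,7-dimethyloctyl 3-[4-(benzyloxy)phenyl]propanoate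
Conditions: 18 (2.5 equiv), FeCl3 (10 mol%), NiBr2·glyme (10 mol%), 4,4′-di-tert-butyl-2,2′-bipyridine (12 mol%), Cs2CO3, MeCN–DMA, 390 nm LEDs, rt
Reagents that add atoms: none
Why: Proposed new method: the ferric carboxylate of 18 undergoes ligand-to-metal charge-transfer homolysis at 390 nm to give the unstabilised primary C5 radical and CO2; monovalent bipyridine-nickel abstracts iodine from 13 and rebinds the C6 radical; the ferrous iron formed reduces this trivalent alkylnickel halide to divalent alkylnickel, which captures the C5 radical and reductively eliminates the C5–C6 bond from trivalent dialkylnickel, returning monovalent nickel and ferric carboxylate, so the coupling is redox-neutral with no pre-activation and touches no stereocentre (C3 and C7 only flank the new bond); the acid is used in excess to suppress iodide homocoupling; closest known reaction types are iridium/nickel decarboxylative sp3–sp3 coupling of α-heteroatom acids with alkyl halides and iron-LMCT/nickel decarboxylative arylation with aryl iodides.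

Step 13
Reactants: 19 (3S,7R)-8-{(4S,5R)-5-[(2R)-2-hydroxybut-3-en-2-yl]-2,2-dimethyl-1,3-dioxolan-4-yl}-3,7-dimethyloctyl 3-[4-(benzyloxy)phenyl]propanoate; 9 (4S,5S)-4-[(2S)-heptan-2-yl]-5-[(2S)-3-iodo-2-methylpropyl]-2,2-dimethyl-1,3-dioxolane
Product: 21 (3S,7R)-8-[(4S,5R)-5-{(2R,6R)-7-[(4S,5S)-5-[(2S)-heptan-2-yl]-2,2-dimethyl-1,3-dioxolan-4-yl]-2-hydroxy-6-methylheptan-2-yl}-2,2-dimethyl-1,3-dioxolan-4-yl]-3,7-dimethyloctyl 3-[4-(benzyloxy)phenyl]propanoate, via alkylborane 20 (not isolated)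
Conditions: 9-BBN (2.5 equiv), THF, rt; then 9 (1.2 equiv), Pd(OAc)2 (5 mol%), PCy3 (10 mol%), K3PO4·H2O, THF–dioxane, rt to 40 °C
Reagents that add atoms: 9-borabicyclo[3.3.1]nonane B1C2CCCC1CCC2 (atoms kept in 20 only)
Why: Anti-Markovnikov hydroboration of the only alkene (the extra 9-BBN covers the tertiary OH) and B-alkyl Suzuki–Miyaura alkyl–alkyl coupling with the primary iodide form C13–C14; the ester survives K3PO4 at rt and no stereocentre is formed.

Step 14
Reactants: 21 (3S,7R)-8-[(4S,5R)-5-{(2R,6R)-7-[(4S,5S)-5-[(2S)-heptan-2-yl]-2,2-dimethyl-1,3-dioxolan-4-yl]-2-hydroxy-6-methylheptan-2-yl}-2,2-dimethyl-1,3-dioxolan-4-yl]-3,7-dimethyloctyl 3-[4-(benzyloxy)phenyl]propanoate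
Product: 23 (3S,7R,9S,10R,11R,15R,17S,18S,19S)-9,10,11,17,18-pentahydroxy-3,7,11,15,19-pentamethyltetracosyl 3-(4-hydroxyphenyl)propanoate (CNP0234982.1), via free phenol bis-acetonide 22 (not isolated)
Conditions: H2 (1 atm), Pd on carbon (Pd/C, 10 wt%), EtOAc, rt; filter; then 2 M aq. HCl, THF, rt
Reagents that add atoms: none
Why: Hydrogenolysis of the aryl benzyl ether followed by acid-catalysed hydrolysis of the two acetonides; the primary alkyl ester survives dilute aqueous acid at rt and no stereocentre is affected.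

## Compound list

1 | dimethyl (4R,5R)-2,2-dimethyl-1,3-dioxolane-4,5-dicarboxylate | COC(=O)[C@@H]1OC(C)(C)O[C@H]1C(=O)OC | starting material
2 | (4R,5R)-5-(methoxycarbonyl)-2,2-dimethyl-1,3-dioxolane-4-carboxylic acid | COC(=O)[C@@H]1OC(C)(C)O[C@H]1C(O)=O | intermediate
3 | (R)-1-bromo-3-chloro-2-methylpropane | BrC[C@H](C)CCl | starting material
4 | methyl (4R,5S)-5-[(2S)-3-chloro-2-methylpropyl]-2,2-dimethyl-1,3-dioxolane-4-carboxylate | COC(=O)[C@@H]1OC(C)(C)O[C@H]1C[C@H](C)CCl | intermediate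
5 | (4R,5S)-5-[(2S)-3-chloro-2-methylpropyl]-2,2-dimethyl-1,3-dioxolane-4-carboxylic acid | OC(=O)[C@@H]1OC(C)(C)O[C@H]1C[C@H](C)CCl | intermediate
6 | (4S,5S)-4-[(2S)-3-chloro-2-methylpropyl]-2,2-dimethyl-5-(prop-1-en-2-yl)-1,3-dioxolane | C=C(C)[C@@H]1OC(C)(C)O[C@H]1C[C@H](C)CCl | intermediate
7 | 9-[(2S)-2-{(4S,5S)-5-[(2S)-3-chloro-2-methylpropyl]-2,2-dimethyl-1,3-dioxolan-4-yl}propyl]-9-borabicyclo[3.3.1]nonane | C1CCC2CCCC1B2C[C@H](C)[C@@H]1OC(C)(C)O[C@H]1C[C@H](C)CCl | intermediate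
8 | (4S,5S)-4-[(2S)-3-chloro-2-methylpropyl]-5-[(2S)-heptan-2-yl]-2,2-dimethyl-1,3-dioxolane | CCCCC[C@H](C)[C@@H]1OC(C)(C)O[C@H]1C[C@H](C)CCl | intermediate
9 | (4S,5S)-4-[(2S)-heptan-2-yl]-5-[(2S)-3-iodo-2-methylpropyl]-2,2-dimethyl-1,3-dioxolane | CCCCC[C@H](C)[C@@H]1OC(C)(C)O[C@H]1C[C@H](C)CI | intermediate
10 | (4R,5S)-5-[(2S)-3-chloro-2-methylpropyl]-N-methoxy-N,2,2-trimethyl-1,3-dioxolane-4-carboxamide | CON(C)C(=O)[C@@H]1OC(C)(C)O[C@H]1C[C@H](C)CCl | intermediate
11 | 1-{(4R,5S)-5-[(2S)-3-chloro-2-methylpropyl]-2,2-dimethyl-1,3-dioxolan-4-yl}ethan-1-one | CC(=O)[C@@H]1OC(C)(C)O[C@H]1C[C@H](C)CCl | intermediate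
12 | (2R)-2-{(4R,5S)-5-[(2S)-3-chloro-2-methylpropyl]-2,2-dimethyl-1,3-dioxolan-4-yl}but-3-en-2-ol | C=C[C@@](C)(O)[C@@H]1OC(C)(C)O[C@H]1C[C@H](C)CCl | intermediate
13 | (2R)-2-{(4R,5S)-5-[(2S)-3-iodo-2-methylpropyl]-2,2-dimethyl-1,3-dioxolan-4-yl}but-3-en-2-ol | C=C[C@@](C)(O)[C@@H]1OC(C)(C)O[C@H]1C[C@H](C)CI | intermediate
14 | (S)-citronellol, (3S)-3,7-dimethyloct-6-en-1-ol | CC(C)=CCC[C@H](C)CCO | starting material
15 | 3-[4-(benzyloxy)phenyl]propanoic acid | OC(=O)CCc1ccc(OCc2ccccc2)cc1 | starting material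
16 | (3S)-3,7-dimethyloct-6-en-1-yl 3-[4-(benzyloxy)phenyl]propanoate | CC(C)=CCC[C@H](C)CCOC(=O)CCc1ccc(OCc2ccccc2)cc1 | intermediate
17 | (3S)-3-methyl-6-oxohexyl 3-[4-(benzyloxy)phenyl]propanoate | O=CCC[C@H](C)CCOC(=O)CCc1ccc(OCc2ccccc2)cc1 | intermediate
18 | (4S)-6-({3-[4-(benzyloxy)phenyl]propanoyl}oxy)-4-methylhexanoic acid | OC(=O)CC[C@H](C)CCOC(=O)CCc1ccc(OCc2ccccc2)cc1 | intermediate
19 | (3S,7R)-8-{(4S,5R)-5-[(2R)-2-hydroxybut-3-en-2-yl]-2,2-dimethyl-1,3-dioxolan-4-yl}-3,7-dimethyloctyl 3-[4-(benzyloxy)phenyl]propanoate | C=C[C@@](C)(O)[C@@H]1OC(C)(C)O[C@H]1C[C@H](C)CCC[C@H](C)CCOC(=O)CCc1ccc(OCc2ccccc2)cc1 | intermediate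
20 | (3S,7R)-8-{(4S,5R)-5-[(2R)-4-(9-borabicyclo[3.3.1]nonan-9-yl)-2-hydroxybutan-2-yl]-2,2-dimethyl-1,3-dioxolan-4-yl}-3,7-dimethyloctyl 3-[4-(benzyloxy)phenyl]propanoate | C1CCC2CCCC1B2CC[C@@](C)(O)[C@@H]1OC(C)(C)O[C@H]1C[C@H](C)CCC[C@H](C)CCOC(=O)CCc1ccc(OCc2ccccc2)cc1 | intermediate
21 | (3S,7R)-8-[(4S,5R)-5-{(2R,6R)-7-[(4S,5S)-5-[(2S)-heptan-2-yl]-2,2-dimethyl-1,3-dioxolan-4-yl]-2-hydroxy-6-methylheptan-2-yl}-2,2-dimethyl-1,3-dioxolan-4-yl]-3,7-dimethyloctyl 3-[4-(benzyloxy)phenyl]propanoate | CCCCC[C@H](C)[C@@H]1OC(C)(C)O[C@H]1C[C@H](C)CCC[C@@](C)(O)[C@@H]2OC(C)(C)O[C@H]2C[C@H](C)CCC[C@H](C)CCOC(=O)CCc1ccc(OCc3ccccc3)cc1 | intermediate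
22 | (3S,7R)-8-[(4S,5R)-5-{(2R,6R)-7-[(4S,5S)-5-[(2S)-heptan-2-yl]-2,2-dimethyl-1,3-dioxolan-4-yl]-2-hydroxy-6-methylheptan-2-yl}-2,2-dimethyl-1,3-dioxolan-4-yl]-3,7-dimethyloctyl 3-(4-hydroxyphenyl)propanoate | CCCCC[C@H](C)[C@@H]1OC(C)(C)O[C@H]1C[C@H](C)CCC[C@@](C)(O)[C@@H]2OC(C)(C)O[C@H]2C[C@H](C)CCC[C@H](C)CCOC(=O)CCc1ccc(O)cc1 | intermediate
23 | (3S,7R,9S,10R,11R,15R,17S,18S,19S)-9,10,11,17,18-pentahydroxy-3,7,11,15,19-pentamethyltetracosyl 3-(4-hydroxyphenyl)propanoate | CCCCC[C@H](C)[C@H](O)[C@@H](O)C[C@H](C)CCC[C@@](C)(O)[C@H](O)[C@@H](O)C[C@H](C)CCC[C@H](C)CCOC(=O)CCc1ccc(O)cc1 | target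

## Step count and risks

Total steps: 14. Longest linear sequence: 8 (steps 1, 2, 3, 4, 5, 6, 13, 14, or equally 1, 2, 7, 8, 9, 12, 13, 14).

Step 12 (the proposed iron/nickel coupling) is the most likely to fail: the cycle is untested for alkyl iodides, homocoupling can compete, and ferric iron may engage the free tertiary alcohol. The fallback sets out from 18 and 13 and comes back at 19. Acid 18 is converted with N-hydroxyphthalimide, N,N′-diisopropylcarbodiimide and catalytic DMAP in CH2Cl2 into its redox-active ester, 1,3-dioxoisoindolin-2-yl (4S)-6-({3-[4-(benzyloxy)phenyl]propanoyl}oxy)-4-methylhexanoate F1. F1 is then joined to iodide 13 by the known thermal nickel-catalysed reductive cross-electrophile coupling of N-hydroxyphthalimide esters with alkyl halides (NiBr2·glyme, 4,4′-di-tert-butyl-2,2′-bipyridine, Zn dust, DMA, rt), giving 19.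

Step 13 is the second risk: a late alkyl–alkyl Suzuki coupling with a β-branched primary iodide may be slow and lose material to β-hydride elimination. The fallback sets out from 9 and 19 and comes back at 22. Iodide 9 is vinylated (CH2=CHMgBr, CuI cat., THF, −20 °C) to (4S,5S)-4-[(2S)-heptan-2-yl]-2,2-dimethyl-5-[(2R)-2-methylpent-4-en-1-yl]-1,3-dioxolane F2. Olefin cross-metathesis of F2 with the vinyl carbinol 19, using the second-generation Grubbs catalyst (H2IMes)(PCy3)Cl2Ru=CHPh in CH2Cl2 at 40 °C, forms the C12=C13 bond and gives (3S,7R)-8-[(4S,5R)-5-{(2R,3E,6R)-7-[(4S,5S)-5-[(2S)-heptan-2-yl]-2,2-dimethyl-1,3-dioxolan-4-yl]-2-hydroxy-6-methylhept-3-en-2-yl}-2,2-dimethyl-1,3-dioxolan-4-yl]-3,7-dimethyloctyl 3-[4-(benzyloxy)phenyl]propanoate F3. Hydrogenation of F3 over Pd/C then saturates the alkene and removes the benzyl group in one operation, giving 22, which is hydrolysed as in step 14.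

Step 8 is the third risk: if the dioxolane oxygen chelates poorly, the Felkin–Anh pathway would give the C11 epimer. The fallback sets out from 4 and comes back at 12, forming the same centre with the roles of the two carbon groups exchanged and the opposite control element. Ester 4 is converted to the Weinreb amide 10, isolated this time, and treated with CH2=CHMgBr to give the enone 1-{(4R,5S)-5-[(2S)-3-chloro-2-methylpropyl]-2,2-dimethyl-1,3-dioxolan-4-yl}prop-2-en-1-one F4. 1,2-Addition of CH3Li in THF at −95 °C (or CH3Ti(O-i-Pr)3), under non-chelating Felkin–Anh control, then delivers methyl to the face that gives 12.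

Further compounds
F1 | step 12 | 1,3-dioxoisoindolin-2-yl (4S)-6-({3-[4-(benzyloxy)phenyl]propanoyl}oxy)-4-methylhexanoate | O=C(CC[C@H](C)CCOC(=O)CCc1ccc(OCc2ccccc2)cc1)ON1C(=O)c2ccccc2C1=O
F2 | step 13 | (4S,5S)-4-[(2S)-heptan-2-yl]-2,2-dimethyl-5-[(2R)-2-methylpent-4-en-1-yl]-1,3-dioxolane | CCCCC[C@H](C)[C@@H]1OC(C)(C)O[C@H]1C[C@H](C)CC=C
F3 | step 13 | (3S,7R)-8-[(4S,5R)-5-{(2R,3E,6R)-7-[(4S,5S)-5-[(2S)-heptan-2-yl]-2,2-dimethyl-1,3-dioxolan-4-yl]-2-hydroxy-6-methylhept-3-en-2-yl}-2,2-dimethyl-1,3-dioxolan-4-yl]-3,7-dimethyloctyl 3-[4-(benzyloxy)phenyl]propanoate | CCCCC[C@H](C)[C@@H]1OC(C)(C)O[C@H]1C[C@H](C)C/C=C/[C@@](C)(O)[C@@H]2OC(C)(C)O[C@H]2C[C@H](C)CCC[C@H](C)CCOC(=O)CCc1ccc(OCc3ccccc3)cc1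
F4 | step 8 | 1-{(4R,5S)-5-[(2S)-3-chloro-2-methylpropyl]-2,2-dimethyl-1,3-dioxolan-4-yl}prop-2-en-1-one | C=CC(=O)[C@@H]1OC(C)(C)O[C@H]1C[C@H](C)CCl
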